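## Retrosynthetic overview

1. In the cyclohexenone ring, the three contiguous carbons C4(OH)–C3(CH3)=C2(OAc) carry oxygen on both outer atoms. With the central carbon at the ketone level they are the C4–C5–C6 unit of 2,2-dimethyl-1,3-dioxan-5-one (protected dihydroxyacetone), whose two α-carbons are both nucleophilic and already oxygenated.
2. The other three ring carbons, C5H2–C6(=alkylidene)–C1(=O), are a 2-(bromomethyl)alk-2-enoyl 1,3-bis-electrophile. Its fully substituted γ-carbon blocks SN2′ attack, so the exocyclic alkene geometry is carried through unchanged.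
3. The only carbocycle is closed by a chiral-enamine α,α′-annulation (C-alkylation, then C-acylation) that forms both ring bonds flanking the oxygenated three-carbon unit and sets the ring carbinol. The temporary dioxane ring and the central ketone (the activating group) are removed afterwards by Wittig methylenation, ketal cleavage and double-bond migration into the diosphenol.
4. The bis-electrophile comes from an ynone: asymmetric transfer hydrogenation sets the side-chain carbinol, and hydroxyl-directed syn-carbomagnesiation/carboxylation sets the tetrasubstituted alkene. The angelate and the enol acetate are introduced last.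

Key step: step 8

Remark on the chemistry: the (2S,5S)-amine 12 is chosen on the model that an electrophile approaches the enamine carbon on the face anti to the neighbouring pyrrolidine methyl group. TBS = tert-butyldimethylsilyl; angelate = (2Z)-2-methylbut-2-enoate.

## Route

Step 1
Reactants: 1 4-methylpent-3-enoic acid
Product: 2 N-methoxy-N,4-dimethylpent-3-enamide
Conditions: CDI, CH2Cl2, 20 °C; then MeNHOMe·HCl, 20 °C
Reagents that add atoms: N,O-dimethylhydroxylamine hydrochloride, CNOC.Cl
Why: Aminolysis of the acyl imidazolide (Weinreb amide formation) proceeds without added base, so the skipped alkene should not move into conjugation; no stereocentre is formed.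

Step 2
Reactants: 2 N-methoxy-N,4-dimethylpent-3-enamide; 3 tert-butyldimethyl(prop-2-yn-1-yloxy)silane
Product: 4 1-[(tert-butyldimethylsilyl)oxy]-7-methyloct-6-en-2-yn-4-one
Conditions: 3, n-BuLi, THF, −78 °C; then 2, −78 → −20 °C; aq. NH4Cl
Reagents that add atoms: none
Why: Weinreb ketone synthesis, in which the chelated tetrahedral intermediate stops the lithium acetylide at the ynone stage and the low temperature keeps the β,γ-alkene in place; no stereocentre is formed.

Step 3
Reactants: 4 1-[(tert-butyldimethylsilyl)oxy]-7-methyloct-6-en-2-yn-4-one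
Product: 5 (4S)-1-[(tert-butyldimethylsilyl)oxy]-7-methyloct-6-en-2-yn-4-ol
Conditions: Ru[(S,S)-TsDPEN–H](p-cymene) (preformed amido complex, 1 mol%), i-PrOH, 25 °C
Reagents that add atoms: none
Why: Noyori–Ikariya asymmetric transfer hydrogenation of an alkynyl ketone, in which the (S,S)-catalyst should deliver hydride and proton to the face that places the alkynyl group in the arene CH/π site and so give the S carbinol, under base-free conditions that spare the skipped alkene.

Step 4
Reactants: 5 (4S)-1-[(tert-butyldimethylsilyl)oxy]-7-methyloct-6-en-2-yn-4-ol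
Product: 7 (4S)-4-[(tert-butyldimethylsilyl)oxy]-7-methyloct-6-en-2-yn-1-ol, via bis-silyl ether 6 (not isolated)
Conditions: TBSOTf, 2,6-lutidine, CH2Cl2, −78 °C; then MeOH, CSA (in excess over lutidine), −10 °C
Reagents that add atoms: tert-butyldimethylsilyl trifluoromethanesulfonate, CC(C)(C)[Si](C)(C)OS(=O)(=O)C(F)(F)F
Why: Silylation of the secondary alcohol followed by acid-catalysed methanolysis, which should cleave the unhindered primary silyl ether much faster than the secondary one; the stereocentre is not touched.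

Step 5
Reactants: 7 (4S)-4-[(tert-butyldimethylsilyl)oxy]-7-methyloct-6-en-2-yn-1-ol
Product: 8 (2E,4S)-4-[(tert-butyldimethylsilyl)oxy]-2-(hydroxymethyl)-3,7-dimethylocta-2,6-dienoic acid
Conditions: MeMgBr (4 equiv), Fe(acac)3 (15 mol%), THF, −78 → 0 °C; then CO2 (1 atm), −30 → 20 °C; aq. citric acid
Reagents that add atoms: methylmagnesium bromide, C[Mg]Br; carbon dioxide, O=C=O
Why: Alkoxide-directed iron-catalysed syn-carbomagnesiation of a propargylic alcohol should place methyl on the alkyne carbon remote from the alkoxide and magnesium on the near one, and carboxylation of that alkenyl Grignard with retention fixes the tetrasubstituted alkene (methyl cis to CO2H, CH2OH cis to the silyloxy-bearing carbon); no stereocentre is formed.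

Step 6
Reactants: 8 (2E,4S)-4-[(tert-butyldimethylsilyl)oxy]-2-(hydroxymethyl)-3,7-dimethylocta-2,6-dienoic acid
Product: 10 pentafluorophenyl (2Z,4S)-2-(bromomethyl)-4-[(tert-butyldimethylsilyl)oxy]-3,7-dimethylocta-2,6-dienoate, via acyl bromide 9 (not isolated)
Conditions: PPh3 (2.4 equiv), CBr4 (2.4 equiv), CH2Cl2, 0 °C; then C6F5OH, 2,6-lutidine, 0 °C
Reagents that add atoms: carbon tetrabromide, BrC(Br)(Br)Br; pentafluorophenol, Oc1c(F)c(F)c(F)c(F)c1F
Why: Appel conditions should convert the primary allylic alcohol to the bromide (SN2 on the alkoxyphosphonium ion) and the acid to the acyl bromide, which pentafluorophenol then esterifies, all under neutral conditions that keep the silyl ether, the stereocentre and the alkene geometry.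

Step 7
Reactants: 11 2,2-dimethyl-1,3-dioxan-5-one; 12 (2S,5S)-2,5-dimethylpyrrolidine
Product: 13 (2S,5S)-1-(2,2-dimethyl-4H-1,3-dioxin-5-yl)-2,5-dimethylpyrrolidine
Conditions: 4 Å molecular sieves, benzene, 40 °C
Reagents that add atoms: none
Why: Enamine condensation of a symmetric ketone with a C2-symmetric secondary amine, so that a single enamine with one defined chiral environment results.

Step 8
Reactants: 10 pentafluorophenyl (2Z,4S)-2-(bromomethyl)-4-[(tert-butyldimethylsilyl)oxy]-3,7-dimethylocta-2,6-dienoate; 13 (2S,5S)-1-(2,2-dimethyl-4H-1,3-dioxin-5-yl)-2,5-dimethylpyrrolidine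
Product: 17 (1R,5S,7E)-7-[(3S)-3-[(tert-butyldimethylsilyl)oxy]-6-methylhept-5-en-2-ylidene]-3,3-dimethyl-2,4-dioxabicyclo[3.3.1]nonane-6,9-dione, via iminium bromide 14 (not isolated), via alkylated enamine 15 (not isolated), via bridged iminium salt 16 (not isolated)
Conditions: MeCN, −20 → 0 °C; then i-Pr2NEt, 50 °C; then NaOAc/AcOH buffer (pH 5), THF–H2O, 20 °C
Reagents that add atoms: water, O
Why: Proposed new method: the chiral enamine is C-alkylated (Stork enamine alkylation) by direct SN2 displacement at the primary allylic bromide, which makes the ring CH2–CH(O) bond; loss of a proton to i-Pr2NEt regenerates the enamine on the unsubstituted side with the new chain axial (allylic 1,3-strain), so that its nucleophilic carbon lies over the pentafluorophenyl ester and attacks it (6-exo-trig addition–elimination, a Claisen-type C-acylation) to make the bond between the ketone carbon and the second oxygen-bearing carbon, and hydrolysis of the bridged iminium ion gives the dione. The closest known reaction type is the α,α′-annulation of cyclic-ketone enamines with 2-(bromomethyl)acrylates or acryloyl chlorides to bicyclo[3.3.1]nonan-9-ones; new here are the alkylation/acylation pairing, the aryl ester as acyl donor and the dioxanone enamine. The carbocycle is closed in the second event as a six-membered ring bridged across the dioxane, and pentafluorophenoxide is too weak a nucleophile to reverse the acylation. The carbinol stereocentre is set in the alkylation, where the electrophile should approach the enamine carbon on the face anti to the adjacent pyrrolidine methyl group of the (2S,5S)-amine and give R; the second bridgehead is forced cis and is erased later, and because the side-chain centre is remote any minor isomer is a separable diastereomer. The step needs SN2 rather than SN2′ attack (secured by the fully substituted γ-carbon, which also preserves the alkene geometry), alkylation before acylation (the hindered conjugated aryl ester is a poor intermolecular acyl donor but should react intramolecularly) and enamine regeneration away from the new stereocentre (secured by allylic strain).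

Step 9
Reactants: 17 (1R,5S,7E)-7-[(3S)-3-[(tert-butyldimethylsilyl)oxy]-6-methylhept-5-en-2-ylidene]-3,3-dimethyl-2,4-dioxabicyclo[3.3.1]nonane-6,9-dione
Product: 18 (1R,5R,7E)-7-[(3S)-3-[(tert-butyldimethylsilyl)oxy]-6-methylhept-5-en-2-ylidene]-3,3-dimethyl-9-methylidene-2,4-dioxabicyclo[3.3.1]nonan-6-one
Conditions: Ph3PCH3Br, KN(SiMe3)2, THF, 0 °C; then 17, −78 → 0 °C
Reagents that add atoms: methyltriphenylphosphonium bromide, C[P+](c1ccccc1)(c1ccccc1)c1ccccc1.[Br-]
Why: Wittig methylenation should take place at the bridging ketone, which is activated by two α-oxygens and cannot enolise, in preference to the hindered cross-conjugated enone carbonyl; no stereocentre is formed (the bridgehead descriptor changes only by priority).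

Step 10
Reactants: 18 (1R,5R,7E)-7-[(3S)-3-[(tert-butyldimethylsilyl)oxy]-6-methylhept-5-en-2-ylidene]-3,3-dimethyl-9-methylidene-2,4-dioxabicyclo[3.3.1]nonan-6-one
Product: 19 (1R,5R,7E)-7-[(3S)-3-hydroxy-6-methylhept-5-en-2-ylidene]-3,3-dimethyl-9-methylidene-2,4-dioxabicyclo[3.3.1]nonan-6-one
Conditions: HF·pyridine, pyridine, THF, 0 → 20 °C
Reagents that add atoms: none
Why: Fluoride-mediated desilylation under pyridine buffering should leave the ketal, the exocyclic alkenes and the carbinol configuration untouched.

Step 11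
Reactants: 19 (1R,5R,7E)-7-[(3S)-3-hydroxy-6-methylhept-5-en-2-ylidene]-3,3-dimethyl-9-methylidene-2,4-dioxabicyclo[3.3.1]nonan-6-one; 20 angelic acid, (2Z)-2-methylbut-2-enoic acid
Product: 22 (1R,5R,7E)-7-[(3S)-3-{[(2Z)-2-methylbut-2-enoyl]oxy}-6-methylhept-5-en-2-ylidene]-3,3-dimethyl-9-methylidene-2,4-dioxabicyclo[3.3.1]nonan-6-one, via mixed anhydride 21 (not isolated)
Conditions: 20, 2,4,6-trichlorobenzoyl chloride, Et3N, toluene, 20 °C; then 19, 80 °C
Reagents that add atoms: 2,4,6-trichlorobenzoyl chloride, O=C(Cl)c1c(Cl)cc(Cl)cc1Cl (its atoms stay in intermediate 21 only)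
Why: Yamaguchi-type esterification through the mixed anhydride, run without a nucleophilic catalyst so that the Z-enoate is not isomerised to the tiglate, acylates the only free hydroxyl at oxygen and therefore retains the S configuration.

Step 12
Reactants: 22 (1R,5R,7E)-7-[(3S)-3-{[(2Z)-2-methylbut-2-enoyl]oxy}-6-methylhept-5-en-2-ylidene]-3,3-dimethyl-9-methylidene-2,4-dioxabicyclo[3.3.1]nonan-6-one
Product: 24 (4R,6E)-2,4-dihydroxy-3-methyl-6-[(3S)-3-{[(2Z)-2-methylbut-2-enoyl]oxy}-6-methylhept-5-en-2-ylidene]cyclohex-2-en-1-one, via methylidene diol 23 (not isolated)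
Conditions: PPTS, MeOH, 25 °C; then Et3N (0.5 equiv), 0 °C
Reagents that add atoms: none
Why: Acid-catalysed transketalisation frees the cis-1,3-diol, and once the bridge is gone the carbinol carbon next to the ketone can enolise, so the β,γ-unsaturated α-ketol should tautomerise (protonation at the exocyclic methylene) to the conjugated diosphenol, which creates the ring methyl group, erases that stereocentre and leaves the R carbinol untouched.

Step 13
Reactants: 24 (4R,6E)-2,4-dihydroxy-3-methyl-6-[(3S)-3-{[(2Z)-2-methylbut-2-enoyl]oxy}-6-methylhept-5-en-2-ylidene]cyclohex-2-en-1-one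
Product: 25 (4R,6E)-2-acetoxy-4-hydroxy-3-methyl-6-[(3S)-3-{[(2Z)-2-methylbut-2-enoyl]oxy}-6-methylhept-5-en-2-ylidene]cyclohex-2-en-1-one (target)
Conditions: Ac2O (1.05 equiv), Et3N, CH2Cl2, −30 °C
Reagents that add atoms: acetic anhydride, CC(=O)OC(C)=O
Why: Chemoselective O-acetylation of the acidic diosphenol hydroxyl through its ammonium enolate, without an acyl-transfer catalyst, should leave the much less acidic secondary allylic alcohol free, and migration of the acetyl group to that alcohol is prevented by their trans disposition across the ring double bond.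

## Compound list

1 | 4-methylpent-3-enoic acid | CC(C)=CCC(=O)O | starting material
2 | N-methoxy-N,4-dimethylpent-3-enamide | CC(C)=CCC(=O)N(C)OC | intermediate
3 | tert-butyldimethyl(prop-2-yn-1-yloxy)silane | C#CCO[Si](C)(C)C(C)(C)C | starting material
4 | 1-[(tert-butyldimethylsilyl)oxy]-7-methyloct-6-en-2-yn-4-one | CC(C)=CCC(=O)C#CCO[Si](C)(C)C(C)(C)C | intermediate
5 | (4S)-1-[(tert-butyldimethylsilyl)oxy]-7-methyloct-6-en-2-yn-4-ol | CC(C)=CC[C@H](O)C#CCO[Si](C)(C)C(C)(C)C | intermediate
6 | (4S)-1,4-bis[(tert-butyldimethylsilyl)oxy]-7-methyloct-6-en-2-yne | CC(C)=CC[C@H](O[Si](C)(C)C(C)(C)C)C#CCO[Si](C)(C)C(C)(C)C | intermediate (not isolated)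
7 | (4S)-4-[(tert-butyldimethylsilyl)oxy]-7-methyloct-6-en-2-yn-1-ol | CC(C)=CC[C@H](O[Si](C)(C)C(C)(C)C)C#CCO | intermediate
8 | (2E,4S)-4-[(tert-butyldimethylsilyl)oxy]-2-(hydroxymethyl)-3,7-dimethylocta-2,6-dienoic acid | OC(=O)/C(CO)=C(\C)[C@@H](O[Si](C)(C)C(C)(C)C)CC=C(C)C | intermediate
9 | (2E,4S)-2-(bromomethyl)-4-[(tert-butyldimethylsilyl)oxy]-3,7-dimethylocta-2,6-dienoyl bromide | O=C(Br)/C(CBr)=C(\C)[C@@H](O[Si](C)(C)C(C)(C)C)CC=C(C)C | intermediate (not isolated)
10 | pentafluorophenyl (2Z,4S)-2-(bromomethyl)-4-[(tert-butyldimethylsilyl)oxy]-3,7-dimethylocta-2,6-dienoate | O=C(Oc1c(F)c(F)c(F)c(F)c1F)/C(CBr)=C(\C)[C@@H](O[Si](C)(C)C(C)(C)C)CC=C(C)C | intermediate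
11 | 2,2-dimethyl-1,3-dioxan-5-one | CC1(C)OCC(=O)CO1 | starting material
12 | (2S,5S)-2,5-dimethylpyrrolidine | C[C@H]1CC[C@H](C)N1 | starting material
13 | (2S,5S)-1-(2,2-dimethyl-4H-1,3-dioxin-5-yl)-2,5-dimethylpyrrolidine | C[C@H]1CC[C@H](C)N1C1=COC(C)(C)OC1 | intermediate
14 | iminium bromide from C-alkylation of 13 by 10 at the enamine carbon (4R on the dioxane ring; side chain as in 10) | C[C@H]1CC[C@H](C)[N+]1=C2COC(C)(C)O[C@@H]2C/C(C(=O)Oc3c(F)c(F)c(F)c(F)c3F)=C(/C)[C@@H](O[Si](C)(C)C(C)(C)C)CC=C(C)C.[Br-] | intermediate (not isolated)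
15 | enamine regenerated from 14 on the unsubstituted side (4R on the dioxin ring) | C[C@H]1CC[C@H](C)N1C2=COC(C)(C)O[C@@H]2C/C(C(=O)Oc3c(F)c(F)c(F)c(F)c3F)=C(/C)[C@@H](O[Si](C)(C)C(C)(C)C)CC=C(C)C | intermediate (not isolated)
16 | bridged iminium pentafluorophenoxide, the 9-(pyrrolidinium-1-ylidene) analogue of 17 | C[C@H]1CC[C@H](C)[N+]1=C2[C@H]3C/C(=C(/C)[C@@H](O[Si](C)(C)C(C)(C)C)CC=C(C)C)C(=O)[C@@H]2OC(C)(C)O3.[O-]c1c(F)c(F)c(F)c(F)c1F | intermediate (not isolated)
17 | (1R,5S,7E)-7-[(3S)-3-[(tert-butyldimethylsilyl)oxy]-6-methylhept-5-en-2-ylidene]-3,3-dimethyl-2,4-dioxabicyclo[3.3.1]nonane-6,9-dione | CC(C)=CC[C@H](O[Si](C)(C)C(C)(C)C)/C(C)=C1\C[C@H]2OC(C)(C)O[C@@H](C1=O)C2=O | intermediate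
18 | (1R,5R,7E)-7-[(3S)-3-[(tert-butyldimethylsilyl)oxy]-6-methylhept-5-en-2-ylidene]-3,3-dimethyl-9-methylidene-2,4-dioxabicyclo[3.3.1]nonan-6-one | CC(C)=CC[C@H](O[Si](C)(C)C(C)(C)C)/C(C)=C1\C[C@H]2OC(C)(C)O[C@@H](C1=O)C2=C | intermediate
19 | (1R,5R,7E)-7-[(3S)-3-hydroxy-6-methylhept-5-en-2-ylidene]-3,3-dimethyl-9-methylidene-2,4-dioxabicyclo[3.3.1]nonan-6-one | CC(C)=CC[C@H](O)/C(C)=C1\C[C@H]2OC(C)(C)O[C@@H](C1=O)C2=C | intermediate
20 | angelic acid, (2Z)-2-methylbut-2-enoic acid | C/C=C(/C)C(=O)O | starting material
21 | (2Z)-2-methylbut-2-enoic 2,4,6-trichlorobenzoic anhydride | C/C=C(/C)C(=O)OC(=O)c1c(Cl)cc(Cl)cc1Cl | intermediate (not isolated)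
22 | (1R,5R,7E)-7-[(3S)-3-{[(2Z)-2-methylbut-2-enoyl]oxy}-6-methylhept-5-en-2-ylidene]-3,3-dimethyl-9-methylidene-2,4-dioxabicyclo[3.3.1]nonan-6-one | C/C=C(/C)C(=O)O[C@@H](CC=C(C)C)/C(C)=C1\C[C@H]2OC(C)(C)O[C@@H](C1=O)C2=C | intermediate
23 | (2R,4R,6E)-2,4-dihydroxy-3-methylidene-6-[(3S)-3-{[(2Z)-2-methylbut-2-enoyl]oxy}-6-methylhept-5-en-2-ylidene]cyclohexan-1-one | C/C=C(/C)C(=O)O[C@@H](CC=C(C)C)/C(C)=C1\C[C@@H](O)C(=C)[C@@H](O)C1=O | intermediate (not isolated)
24 | (4R,6E)-2,4-dihydroxy-3-methyl-6-[(3S)-3-{[(2Z)-2-methylbut-2-enoyl]oxy}-6-methylhept-5-en-2-ylidene]cyclohex-2-en-1-one | C/C=C(/C)C(=O)O[C@@H](CC=C(C)C)/C(C)=C1\C[C@@H](O)C(C)=C(O)C1=O | intermediate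
25 | (4R,6E)-2-acetoxy-4-hydroxy-3-methyl-6-[(3S)-3-{[(2Z)-2-methylbut-2-enoyl]oxy}-6-methylhept-5-en-2-ylidene]cyclohex-2-en-1-one | C/C=C(/C)C(=O)O[C@@H](CC=C(C)C)/C(C)=C1\C[C@@H](O)C(C)=C(OC(C)=O)C1=O | target

## Step count and risks

Total step count: 13. Longest linear sequence: 12 steps (steps 1–6, then 8–13); step 7 is a one-step side branch.

Steps most likely to fail:

1. Step 8 (proposed new method). The intramolecular C-acylation may be slower than equilibration of the enamine toward the substituted carbon, which would erode the configuration of the new carbinol carbon, or the bridged non-enolisable β-diketone may be opened by retro-Claisen attack of the liberated amine during hydrolysis. Fallback with known chemistry: starting from 10 and 13, only the Stork enamine C-alkylation is run (MeCN, 0 °C) and the iminium ion is hydrolysed at once with acetate buffer to give pentafluorophenyl (2E,4S)-4-[(tert-butyldimethylsilyl)oxy]-2-{[(4R)-2,2-dimethyl-5-oxo-1,3-dioxan-4-yl]methyl}-3,7-dimethylocta-2,6-dienoate F1. The ring is then closed in a separate soft-enolisation Claisen acylation (MgBr2·OEt2, i-Pr2NEt, CH2Cl2, 0 °C), in which the magnesium enolate on the unsubstituted side is C-acylated by the aryl ester, returning to 17.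

2. Step 12. The methylidene-to-methyl migration may stall, or the 3-methylidene-2,4-diol array may ionise at an allylic carbinol and lose water toward an aromatic catechol before the double bond has moved.

3. Step 11. The angeloyl unit may isomerise from Z to E (tiglate) during activation, or acyl transfer to the hindered allylic alcohol may be too slow. Fallback: starting from 19, the alcohol is esterified with 2-[bis(2,2,2-trifluoroethoxy)phosphoryl]propanoic acid (DCC, DMAP, CH2Cl2) to give the phosphonate ester F2 (epimeric at the phosphonate carbon). A Still–Gennari olefination with acetaldehyde (KN(SiMe3)2, 18-crown-6, THF, −78 °C) then builds the Z-enoate on the molecule, returning to 22.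

Further compounds

F1 | step 8 | pentafluorophenyl (2E,4S)-4-[(tert-butyldimethylsilyl)oxy]-2-{[(4R)-2,2-dimethyl-5-oxo-1,3-dioxan-4-yl]methyl}-3,7-dimethylocta-2,6-dienoate | CC1(C)OCC(=O)[C@@H](C/C(C(=O)Oc2c(F)c(F)c(F)c(F)c2F)=C(/C)[C@@H](O[Si](C)(C)C(C)(C)C)CC=C(C)C)O1
F2 | step 11 | 2-[bis(2,2,2-trifluoroethoxy)phosphoryl]propanoate (2RS) of alcohol 19 | CC(C(=O)O[C@@H](CC=C(C)C)/C(C)=C1\C[C@H]2OC(C)(C)O[C@@H](C1=O)C2=C)P(=O)(OCC(F)(F)F)OCC(F)(F)F
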